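The rate constants are invented; no experiment stands behind them.

In a one-step world, with nucleophile held at saturation, the electrophile lives 0.115 s, far shorter than the run.

electrophile 5.0 × 10⁻⁴ M; free base 0.750 mM; gas 0.031 mM (held); time 10 s

    electrophile + nucleophile → acid set free + target (k1 = 2.8 × 10⁵ /M/s)
    nucleophile + acid set free ⇌ protonated nucleophile, settled at all times (K2 = 4.2 × 10⁷ /M)
    acid set free + free base ⇌ salt of the base, settled at all times (K3 = 3900 /M)
    gas ⇌ nucleophile, rate k4*(csat - [nucleophile]) (k4 = 3.1 /s, csat = 0.031 mM)
    target ⇌ isomer of the product (K5 = 2.1, k5 = 0.35 /s)
    nucleophile + target ⇌ idle adduct, settled at all times (K6 = 18000 /M)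

- target is meant together with its idle adduct
- at the start none of nucleophile is dissolved
- run time (flask): 10 s

- part of the electrophile that has reacted at 10 s
- share of free nucleophile in free nucleophile and protonated nucleophile together, at 10 s

Our second way counts what the gas brings in. At full drive, as at the start when none of the nucleophile is dissolved, transfer delivers 0.0961 mM/s. Each electrophile uses one nucleophile in the first step, and we charge a second for the acid it sets free. The gas then needs 10.4 s to pay for this flask's charge. This time, twice the charged electrophile divided by the full-drive transfer rate, is the feed time. The asked time over the feed time gives 96.1% reacted, and the two ways part, for the first puts the electrophile's life far below the feed time.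

Turned into times at the charged amounts, the constants show which way cheats:

| What happens | Time |
|---|---|
| electrophile used, nucleophile at saturation | 0.115 s |
| dissolved nucleophile used by charged electrophile | 7.14 ms |
| dissolved nucleophile refilled by the gas | 0.323 s |
| whole charge paid for (feed time) | 10.4 s |

Dissolved nucleophile is used far faster than it is refilled, so in this flask, while the electrophile stands near its charge, the dissolved level stays below saturation, and the one-step reckoning cheats. Refilling takes longer than use, so we take gas transfer as the rate-limiting step of this flask. At the charged electrophile the level where supply meets use is 3.43 × 10⁻⁷ M, far below saturation. At that level, equilibrium constant times amount comes to 14.4 for nucleophile against 2.93 for free base, so charging two nucleophiles is slightly high but fair. We commit to 96.1% and reckon no free share.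

The forecast gives 91% (84% to 96%), lower than our figure, and a free share of 0.7% (0.4% to 1.5%), holding that “roughly two nucleophiles are used per electrophile”.

The flask gives 92.9% reacted and a free share of 0.746%. At 5.00 s this flask had used 50.0% of its electrophile. The neighbour flask charged with 8.5 × 10⁻⁴ M of electrophile has a feed time of 17.7 s, and the asked time over that feed time gives 56.5%. The simulated neighbour reached 60.3%.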